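The easy mistake is to carry a ring yield in percent from one charge to another: the teal run reads 75.7 % ring at 4.00 h, the green run 63.8 % at 4.00 h.

| flask | starting material | remark | time |
|---|---|---|---|
| teal | 0.54 M | run made earlier |  |
| green | 1.2 M | run made earlier |  |
| flask | 0.80 M |  | 6.0 h |

| run | time / h | ring / % | starting material / % |
|---|---|---|---|
| teal | 0.250 | 12.7 | 81.8 |
| teal | 0.500 | 21.5 | 66.0 |
| teal | 0.833 | 35.0 | 52.6 |
| teal | 1.33 | 46.9 | 36.6 |
| teal | 2.00 | 58.2 | 23.8 |
| teal | 4.00 | 75.7 | 10.0 |
| green | 0.667 | 27.6 | 50.0 |
| green | 1.33 | 39.4 | 30.3 |
| green | 2.00 | 49.4 | 19.8 |
| green | 2.50 | 54.1 | 15.9 |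
| green | 3.00 | 57.3 | 13.6 |
| green | 4.00 | 63.8 | 9.1 |

(scatter of a reading: 1 percentage point)

- percent here means starting material units held: one open dimer or side product counts as two
- the earlier runs were read with a standard deviation of 1 percentage point

1. concentration of ring at 6.0 h, in M
2. concentration of starting material at 6.0 h, in M
3. concentration of side product at 6.0 h, in M
4. concentration of open dimer at 6.0 h, in M

I take the ring step as first order and the loss to open dimer as second order in [starting material], so ring gained over other material lost varies inversely with [starting material]. I multiply that ratio by the mean [starting material], at the reading where about half is gone. Teal gives 1.16 M, green 1.11 M, mean 1.14 M. Divided by the flask's charge this gives 1.42, the selectivity factor as I read it from these runs: the rate of use by the ring step over that by the dimer step at the charged amount.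

Integrated to full use with nothing returning, the ring share is the factor times ln of one plus its inverse: 75.7 % for the flask. Stopped at the amount left at the last readings, the same integral gives 72.0 % for teal and 59.6 % for green. The readings stand higher, by 3.7 points and 4.2 points against a scatter of 1 point. So one number is not quite enough, and I read the excess as open dimer returning. Unused starting material pulls the other way; I take the two as offsetting and commit to 0.606 M ring in the flask.

The forecast gives 0.63 M ring, above my figure, with 0.036 M starting material, 0.028 M side product and 0.04 M open dimer at 6.0 h, adding: “The split is poorly determined.”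

The flask gives 0.613 M ring, 0.0397 M starting material, 0.0205 M side product and 0.0514 M open dimer.

    starting material → ring (k = 0.00957 min⁻¹)
    2 starting material ⇌ open dimer (K = 1.90 M⁻¹, k = 0.00477 M⁻¹ min⁻¹)
    starting material + ring → side product (k = 9.92 × 10⁻⁴ M⁻¹ min⁻¹)
    ring → over-reaction product (k = 2.42 × 10⁻⁵ min⁻¹)

In the flask at 6.00 h the ring step uses starting material 25 times as fast as the forward step to open dimer alone. In the neighbouring flask charged at 1.4 M, the selectivity factor as I read it drops to 0.811 and the full-use share with nothing returning to 65.2 %, and that flask holds 68.1 % ring at 6.00 h.

The earlier runs and the new flask are simulated for substances that don't exist; noise was put on by code.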